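The target is epicatechin gallate-(4β→8)-epicatechin gallate-(4β→8)-catechin. The route rests on cutting pyran ring C of the upper unit U at O1–C2 and C3–C4: its diarylmethine C4, which carries C8 of the middle unit M, is the methide carbon of an o-quinone methide of ring A of U. One acid-catalysed hetero-Diels–Alder addition of a (Z)-β-silylstyrene closes ring C, makes both bonds and sets C2, C3 and C4, with silicon as the latent 3-hydroxyl. The precursor is a benzhydrol joining C8 of benzylated, 3-O-silylated epicatechin to a 2-hydroxy-4,6-bis(benzyloxy)phenyl ring. Oxidation at silicon, C4 activation of M, coupling to catechin and hydrogenolysis finish the synthesis.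

Key step: step 11

Remarks on the chemistry:
- The target is read as two (2R,3R)-epicatechin 3-O-gallate units (U, M) and one (2R,3S)-catechin unit (L), joined by two 4β→8 bonds (2,3-cis-3,4-trans in U and M). The structures of the two key-step partners and of the cycloadduct agree with this reading and are used unchanged.
- One weakness is corrected: a free ortho-phenol would quench the aryllithium that builds the benzhydrol, so that phenol is carried as an allyl ether and freed in the step before the key step.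
- Which antipode of the chiral acid is matched to the stereocentres of M cannot be predicted; the enantiomer used is chosen to deliver 17.
- Abbreviations: Bn = benzyl; TBS = tert-butyldimethylsilyl; TRIP = 3,3′-bis(2,4,6-triisopropylphenyl)-1,1′-binaphthyl-2,2′-diyl hydrogen phosphate; α = face of the C2 aryl group of a flavan unit, β = opposite face.

**Route**

Step 1
Reactants: 1 (−)-epicatechin
Product: 2 5,7,3′,4′-tetra-O-benzyl-(−)-epicatechin
Conditions: BnBr (4.4 equiv), K2CO3, DMF, 0 °C → rt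
Reagents that add atoms: benzyl bromide, BrCc1ccccc1
Why: Williamson etherification in which carbonate ionises only the four phenols, so the secondary 3-hydroxyl stays free and C2 and C3 are untouched.

Step 2
Reactants: 2 5,7,3′,4′-tetra-O-benzyl-(−)-epicatechin
Product: 3 5,7,3′,4′-tetra-O-benzyl-3-O-TBS-epicatechin
Conditions: TBSCl, imidazole, DMF, rt
Reagents that add atoms: tert-butyldimethylsilyl chloride, CC(C)(C)[Si](C)(C)Cl
Why: Imidazole-promoted silylation of the secondary alcohol gives an ether that tolerates organolithium and weak acid and falls to fluoride later.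

Step 3
Reactants: 3 5,7,3′,4′-tetra-O-benzyl-3-O-TBS-epicatechin
Product: 4 8-bromo-5,7,3′,4′-tetra-O-benzyl-3-O-TBS-epicatechin
Conditions: NBS (1.0 equiv), CH2Cl2, −78 → 0 °C
Reagents that add atoms: N-bromosuccinimide, O=C1CCC(=O)N1Br
Why: Electrophilic aromatic bromination of the phloroglucinol-type ring A, which in 3-O-silylated tetra-O-benzyl flavan-3-ols goes to C8 in preference to C6.

Step 4
Reactants: 5 2,4,6-trihydroxybenzaldehyde
Product: 6 2,4-bis(benzyloxy)-6-hydroxybenzaldehyde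
Conditions: BnBr (2.1 equiv), K2CO3, DMF, rt
Reagents that add atoms: benzyl bromide, BrCc1ccccc1
Why: Williamson etherification that stops at the dibenzyl ether because the last hydroxyl is hydrogen-bonded to the formyl group and is the least nucleophilic.

Step 5
Reactants: 6 2,4-bis(benzyloxy)-6-hydroxybenzaldehyde
Product: 7 2-(allyloxy)-4,6-bis(benzyloxy)benzaldehyde
Conditions: allyl bromide, K2CO3, DMF, 60 °C
Reagents that add atoms: allyl bromide, C=CCBr
Why: Williamson O-allylation of the chelated phenol on warming masks the one acidic proton with a group that can later be removed without acid, fluoride or hydrogen.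

Step 6
Reactants: 4 8-bromo-5,7,3′,4′-tetra-O-benzyl-3-O-TBS-epicatechin; 7 2-(allyloxy)-4,6-bis(benzyloxy)benzaldehyde
Product: 9 8-{[2-(allyloxy)-4,6-bis(benzyloxy)phenyl](hydroxy)methyl}-5,7,3′,4′-tetra-O-benzyl-3-O-TBS-epicatechin (both carbinol epimers), via 8-lithio-tetra-O-benzyl-3-O-TBS-epicatechin 8 (not isolated)
Conditions: t-BuLi (2.0 equiv), THF, −78 °C; then 7, −78 → −20 °C; H2O
Reagents that add atoms: none
Why: Bromine–lithium exchange at C8 followed by 1,2-addition of the aryllithium to the aldehyde, the carbinol centre being formed as both epimers, which is harmless because it becomes planar in step 11.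

Step 7
Reactants: 9 8-{[2-(allyloxy)-4,6-bis(benzyloxy)phenyl](hydroxy)methyl}-5,7,3′,4′-tetra-O-benzyl-3-O-TBS-epicatechin
Product: 10 8-{[2-hydroxy-4,6-bis(benzyloxy)phenyl](hydroxy)methyl}-5,7,3′,4′-tetra-O-benzyl-3-O-TBS-epicatechin (both carbinol epimers)
Conditions: Pd(PPh3)4 (5 mol %), morpholine, THF, rt; Et3N-buffered silica
Reagents that add atoms: none
Why: Tsuji–Trost deallylation, in which the allyl group passes through a π-allylpalladium complex to morpholine under non-acidic conditions that spare the ionisable benzhydrol, the TBS ether and the benzyl ethers.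

Step 8
Reactants: 11 3,4-bis(benzyloxy)benzaldehyde
Product: 12 1,2-bis(benzyloxy)-4-ethynylbenzene
Conditions: dimethyl (1-diazo-2-oxopropyl)phosphonate, K2CO3, MeOH/THF, rt
Reagents that add atoms: dimethyl (1-diazo-2-oxopropyl)phosphonate, COP(=O)(OC)C(=[N+]=[N-])C(C)=O
Why: Seyferth–Gilbert homologation with the Ohira–Bestmann reagent turns the aryl aldehyde into the terminal alkyne under mild base.

Step 9
Reactants: 12 1,2-bis(benzyloxy)-4-ethynylbenzene
Product: 14 benzyl{[3,4-bis(benzyloxy)phenyl]ethynyl}dimethylsilane, via lithium arylacetylide 13 (not isolated)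
Conditions: n-BuLi, THF, −78 °C; then BnMe2SiCl, −78 °C → rt
Reagents that add atoms: benzylchlorodimethylsilane, C[Si](C)(Cl)Cc1ccccc1
Why: Deprotonation of the terminal alkyne and substitution at silicon install the benzyldimethylsilyl group, which is stable to acid yet can later be opened by fluoride.

Step 10
Reactants: 14 benzyl{[3,4-bis(benzyloxy)phenyl]ethynyl}dimethylsilane
Product: 15 (Z)-benzyl{2-[3,4-bis(benzyloxy)phenyl]ethenyl}dimethylsilane
Conditions: H2 (1 atm), Pd/CaCO3–Pb(OAc)2 (Lindlar catalyst), quinoline, EtOAc, rt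
Reagents that add atoms: none
Why: Lindlar semi-hydrogenation adds hydrogen syn to the alkynylsilane and so gives the Z alkene, while the poisoned catalyst leaves the benzyl ethers alone.

Step 11
Reactants: 10 8-{[2-hydroxy-4,6-bis(benzyloxy)phenyl](hydroxy)methyl}-5,7,3′,4′-tetra-O-benzyl-3-O-TBS-epicatechin; 15 (Z)-benzyl{2-[3,4-bis(benzyloxy)phenyl]ethenyl}dimethylsilane
Product: 17 protected U–M dimer with benzyldimethylsilyl at C3 of U (ring C of U: 2-aryl α, 3-silyl α, 4-aryl β; 2,3-cis-3,4-trans), via o-quinone methide of ring A of U 16 (not isolated)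
Conditions: TRIP (10 mol %, enantiomer giving 4R in U), 15 (3 equiv), 4 Å molecular sieves, CH2Cl2, −20 °C, slow addition of 10
Reagents that add atoms: none
Why: Proposed new method: the phosphoric acid ionises benzhydrol 10 with loss of water to the hydrogen-bonded o-quinone methide 16, whose methide carbon (future C4 of U) is attacked by the silicon-bearing carbon of 15 while the charge growing at the benzylic carbon is held by the 4-benzyloxyaryl ring and by hyperconjugation with C–Si, so that the quinone oxygen closes on that carbon from the same alkene face in a concerted, asynchronous inverse-demand [4+2] addition. The closest known reaction type is the Brønsted-acid-catalysed hetero-Diels–Alder reaction of o-quinone methides, made from o-hydroxybenzyl alcohols, with styrenes to give 2,4-diarylchromans; a (Z)-β-silylstyrene as the 2π partner and a 2,4-trans product have not been shown. Ring C of U, the only ring formed, closes by this intermolecular [4+2] annulation (bonds C3–C4 and O1–C2), which in the stepwise limit ends as a six-membered closure of the phenolic oxygen on a β-silyl benzylic cation anti to silicon. The C2/C3 cis relation is copied from the Z alkene by suprafacial addition; the C3/C4 trans relation should follow from a methide whose flavanyl group lies syn to the quinone oxygen (the anti site is blocked by the neighbouring 5-benzyloxy group) combined with endo placement of the styryl aryl group; the absolute sense at C4, which fixes C3 and C2 with it, is left to the chiral phosphate bound at the methide oxygen, because the C2 and C3 centres of M are remote. The step needs regioselectivity (silicon-bearing carbon to C4, not to O1), secured by the polarisation of the β-silylstyrene, and chemoselectivity against self-arylation of the methide and protodesilylation, served by slow addition of 10 to excess 15, a weak acid and sieves.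

Step 12
Reactants: 17 protected U–M dimer with benzyldimethylsilyl at C3 of U
Product: 19 octa-O-benzyl procyanidin B2 (octa-O-benzyl epicatechin-(4β→8)-epicatechin with both 3-hydroxyls free), via C3-hydroxydimethylsilyl diol 18 (not isolated)
Conditions: Bu4NF, THF, 0 °C → rt; then KHCO3, 30% H2O2, MeOH/THF, rt → 40 °C
Reagents that add atoms: hydrogen peroxide, OO
Why: Tamao–Fleming oxidation in which fluoride removes the benzyl group from silicon and the TBS ether to give silanol 18, after which C3 shifts from silicon to the peroxide oxygen with retention, so the new hydroxyl stays cis to the C2 aryl and trans to the C4 aryl group as in epicatechin (the axial C3–Si bond is gauche to C2–O1, which disfavours β-elimination).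

Step 13
Reactants: 19 octa-O-benzyl procyanidin B2
Product: 20 octa-O-benzyl procyanidin B2 carrying a 4β-(2-ethoxyethoxy) group at C4 of M
Conditions: DDQ, 2-ethoxyethanol, CH2Cl2, rt
Reagents that add atoms: 2-ethoxyethanol, CCOCCO
Why: DDQ benzylic oxidation, in which hydride leaves the C4 methylene of M (the only CH2 benzylic to a phloroglucinol-type ring) and the alcohol adds to the cation anti to the C2 aryl and C3 hydroxyl groups, the C4 methine of U being shielded and poorly aligned with its aryl π systems.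

Step 14
Reactants: 20 octa-O-benzyl procyanidin B2 carrying a 4β-(2-ethoxyethoxy) group at C4 of M; 21 3,4,5-tris(benzyloxy)benzoic acid
Product: 22 3-O-galloylated dimer (both 3-hydroxyls esterified with tri-O-benzylgalloyl; 4β-(2-ethoxyethoxy) at C4 of M)
Conditions: 21 (4 equiv), DCC, DMAP, CH2Cl2, rt → 40 °C
Reagents that add atoms: none
Why: Steglich esterification acylates both secondary hydroxyls without touching stereocentres or the acid-labile C4 ether.

Step 15
Reactants: 23 (+)-catechin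
Product: 24 5,7,3′,4′-tetra-O-benzyl-(+)-catechin
Conditions: BnBr (4.4 equiv), K2CO3, DMF, rt
Reagents that add atoms: benzyl bromide, BrCc1ccccc1
Why: Williamson etherification of the four phenols leaves the 3-hydroxyl free and C8 nucleophilic.

Step 16
Reactants: 22 3-O-galloylated dimer with 4β-(2-ethoxyethoxy) at C4 of M; 24 5,7,3′,4′-tetra-O-benzyl-(+)-catechin
Product: 25 octadeca-O-benzyl trimer (protected epicatechin gallate-(4β→8)-epicatechin gallate-(4β→8)-catechin)
Conditions: Me3SiOTf (0.5 equiv), 24 (4 equiv), CH2Cl2, −20 °C; NaHCO3 quench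
Reagents that add atoms: none
Why: Lewis-acid ionisation of the C4 ether to the flavan-4-yl cation and Friedel–Crafts attack by C8 of excess 24 anti to the 3-O-galloyl and C2 aryl groups should give the 4β (3,4-trans) bond, as in known procyanidin couplings, and so sets C4 of M.

Step 17
Reactants: 25 octadeca-O-benzyl trimer
Product: 26 epicatechin 3-O-gallate-(4β→8)-epicatechin 3-O-gallate-(4β→8)-catechin (CNP0269915.2)
Conditions: H2 (1 atm), Pd(OH)2/C, THF/MeOH/H2O, rt
Reagents that add atoms: none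
Why: Hydrogenolysis removes all eighteen benzyl ethers while the gallate esters, both interflavan bonds and every stereocentre stay intact.

**Compound list**

1 | (−)-epicatechin, (2R,3R) | O[C@@H]1Cc2c(O)cc(O)cc2O[C@@H]1c1ccc(O)c(O)c1 | starting material
2 | 5,7,3′,4′-tetra-O-benzyl-(−)-epicatechin | O[C@@H]1Cc2c(OCc9ccccc9)cc(OCc9ccccc9)cc2O[C@@H]1c1ccc(OCc9ccccc9)c(OCc9ccccc9)c1 | intermediate
3 | 5,7,3′,4′-tetra-O-benzyl-3-O-TBS-epicatechin | CC(C)(C)[Si](C)(C)O[C@@H]1Cc2c(OCc9ccccc9)cc(OCc9ccccc9)cc2O[C@@H]1c1ccc(OCc9ccccc9)c(OCc9ccccc9)c1 | intermediate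
4 | 8-bromo-5,7,3′,4′-tetra-O-benzyl-3-O-TBS-epicatechin | CC(C)(C)[Si](C)(C)O[C@@H]1Cc2c(OCc9ccccc9)cc(OCc9ccccc9)c(Br)c2O[C@@H]1c1ccc(OCc9ccccc9)c(OCc9ccccc9)c1 | intermediate
5 | 2,4,6-trihydroxybenzaldehyde | O=Cc1c(O)cc(O)cc1O | starting material
6 | 2,4-bis(benzyloxy)-6-hydroxybenzaldehyde | O=Cc1c(O)cc(OCc9ccccc9)cc1OCc9ccccc9 | intermediate
7 | 2-(allyloxy)-4,6-bis(benzyloxy)benzaldehyde | C=CCOc1cc(OCc9ccccc9)cc(OCc9ccccc9)c1C=O | intermediate
8 | 8-lithio-5,7,3′,4′-tetra-O-benzyl-3-O-TBS-epicatechin | CC(C)(C)[Si](C)(C)O[C@@H]1Cc2c(OCc9ccccc9)cc(OCc9ccccc9)c([Li])c2O[C@@H]1c1ccc(OCc9ccccc9)c(OCc9ccccc9)c1 | intermediate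
9 | 8-{[2-(allyloxy)-4,6-bis(benzyloxy)phenyl](hydroxy)methyl}-5,7,3′,4′-tetra-O-benzyl-3-O-TBS-epicatechin, both carbinol epimers | CC(C)(C)[Si](C)(C)O[C@@H]1Cc2c(OCc9ccccc9)cc(OCc9ccccc9)c(C(O)c3c(OCC=C)cc(OCc9ccccc9)cc3OCc9ccccc9)c2O[C@@H]1c1ccc(OCc9ccccc9)c(OCc9ccccc9)c1 | intermediate
10 | 8-{[2-hydroxy-4,6-bis(benzyloxy)phenyl](hydroxy)methyl}-5,7,3′,4′-tetra-O-benzyl-3-O-TBS-epicatechin, both carbinol epimers (key-step precursor) | CC(C)(C)[Si](C)(C)O[C@@H]1Cc2c(OCc9ccccc9)cc(OCc9ccccc9)c(C(O)c3c(O)cc(OCc9ccccc9)cc3OCc9ccccc9)c2O[C@@H]1c1ccc(OCc9ccccc9)c(OCc9ccccc9)c1 | intermediate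
11 | 3,4-bis(benzyloxy)benzaldehyde | O=Cc1ccc(OCc9ccccc9)c(OCc9ccccc9)c1 | starting material
12 | 1,2-bis(benzyloxy)-4-ethynylbenzene | C#Cc1ccc(OCc9ccccc9)c(OCc9ccccc9)c1 | intermediate
13 | lithium [3,4-bis(benzyloxy)phenyl]acetylide | [Li]C#Cc1ccc(OCc9ccccc9)c(OCc9ccccc9)c1 | intermediate
14 | benzyl{[3,4-bis(benzyloxy)phenyl]ethynyl}dimethylsilane | C[Si](C)(Cc1ccccc1)C#Cc1ccc(OCc9ccccc9)c(OCc9ccccc9)c1 | intermediate
15 | (Z)-benzyl{2-[3,4-bis(benzyloxy)phenyl]ethenyl}dimethylsilane | C[Si](C)(Cc1ccccc1)/C=C\c1ccc(OCc9ccccc9)c(OCc9ccccc9)c1 | intermediate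
16 | o-quinone methide: 3,5-bis(benzyloxy)-6-(arylmethylidene)cyclohexa-2,4-dien-1-one, aryl = C8 of 3; exocyclic alkene geometry not fixed | CC(C)(C)[Si](C)(C)O[C@@H]1Cc2c(OCc9ccccc9)cc(OCc9ccccc9)c(C=C3C(=O)C=C(OCc9ccccc9)C=C3OCc9ccccc9)c2O[C@@H]1c1ccc(OCc9ccccc9)c(OCc9ccccc9)c1 | intermediate
17 | protected U–M dimer: octa-O-benzyl, 3-O-TBS on M, benzyldimethylsilyl at C3 of U; ring C of U 2,3-cis-3,4-trans (2-aryl α, 3-Si α, 4-aryl β) | CC(C)(C)[Si](C)(C)O[C@@H]1Cc2c(OCc9ccccc9)cc(OCc9ccccc9)c([C@H]3c4c(OCc9ccccc9)cc(OCc9ccccc9)cc4O[C@H](c4ccc(OCc9ccccc9)c(OCc9ccccc9)c4)[C@@H]3[Si](C)(C)Cc9ccccc9)c2O[C@@H]1c1ccc(OCc9ccccc9)c(OCc9ccccc9)c1 | intermediate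
18 | octa-O-benzyl U–M dimer with hydroxydimethylsilyl at C3 of U and free 3-hydroxyl on M | O[C@@H]1Cc2c(OCc9ccccc9)cc(OCc9ccccc9)c([C@H]3c4c(OCc9ccccc9)cc(OCc9ccccc9)cc4O[C@H](c4ccc(OCc9ccccc9)c(OCc9ccccc9)c4)[C@@H]3[Si](C)(C)O)c2O[C@@H]1c1ccc(OCc9ccccc9)c(OCc9ccccc9)c1 | intermediate
19 | octa-O-benzyl procyanidin B2: octa-O-benzyl epicatechin-(4β→8)-epicatechin, both 3-hydroxyls free | O[C@@H]1Cc2c(OCc9ccccc9)cc(OCc9ccccc9)c([C@H]3c4c(OCc9ccccc9)cc(OCc9ccccc9)cc4O[C@H](c4ccc(OCc9ccccc9)c(OCc9ccccc9)c4)[C@@H]3O)c2O[C@@H]1c1ccc(OCc9ccccc9)c(OCc9ccccc9)c1 | intermediate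
20 | octa-O-benzyl procyanidin B2 with 4β-(2-ethoxyethoxy) at C4 of M | O[C@@H]1[C@@H](OCCOCC)c2c(OCc9ccccc9)cc(OCc9ccccc9)c([C@H]3c4c(OCc9ccccc9)cc(OCc9ccccc9)cc4O[C@H](c4ccc(OCc9ccccc9)c(OCc9ccccc9)c4)[C@@H]3O)c2O[C@@H]1c1ccc(OCc9ccccc9)c(OCc9ccccc9)c1 | intermediate
21 | 3,4,5-tris(benzyloxy)benzoic acid | OC(=O)c1cc(OCc9ccccc9)c(OCc9ccccc9)c(OCc9ccccc9)c1 | starting material
22 | compound 20 with both 3-hydroxyls esterified by 3,4,5-tris(benzyloxy)benzoyl | O=C(O[C@@H]1[C@@H](OCCOCC)c2c(OCc9ccccc9)cc(OCc9ccccc9)c([C@H]3c4c(OCc9ccccc9)cc(OCc9ccccc9)cc4O[C@H](c4ccc(OCc9ccccc9)c(OCc9ccccc9)c4)[C@@H]3OC(=O)c3cc(OCc9ccccc9)c(OCc9ccccc9)c(OCc9ccccc9)c3)c2O[C@@H]1c1ccc(OCc9ccccc9)c(OCc9ccccc9)c1)c1cc(OCc9ccccc9)c(OCc9ccccc9)c(OCc9ccccc9)c1 | intermediate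
23 | (+)-catechin, (2R,3S) | O[C@H]1Cc2c(O)cc(O)cc2O[C@@H]1c1ccc(O)c(O)c1 | starting material
24 | 5,7,3′,4′-tetra-O-benzyl-(+)-catechin | O[C@H]1Cc2c(OCc9ccccc9)cc(OCc9ccccc9)cc2O[C@@H]1c1ccc(OCc9ccccc9)c(OCc9ccccc9)c1 | intermediate
25 | octadeca-O-benzyl trimer: target with every phenol benzylated, 3-hydroxyl of L free | O=C(O[C@@H]1[C@@H](c2c(OCc9ccccc9)cc(OCc9ccccc9)c3c2O[C@H](c2ccc(OCc9ccccc9)c(OCc9ccccc9)c2)[C@@H](O)C3)c2c(OCc9ccccc9)cc(OCc9ccccc9)c([C@H]3c4c(OCc9ccccc9)cc(OCc9ccccc9)cc4O[C@H](c4ccc(OCc9ccccc9)c(OCc9ccccc9)c4)[C@@H]3OC(=O)c3cc(OCc9ccccc9)c(OCc9ccccc9)c(OCc9ccccc9)c3)c2O[C@@H]1c1ccc(OCc9ccccc9)c(OCc9ccccc9)c1)c1cc(OCc9ccccc9)c(OCc9ccccc9)c(OCc9ccccc9)c1 | intermediate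
26 | epicatechin 3-O-gallate-(4β→8)-epicatechin 3-O-gallate-(4β→8)-catechin (CNP0269915.2) | O=C(O[C@@H]1[C@@H](c2c(O)cc(O)c3c2O[C@H](c2ccc(O)c(O)c2)[C@@H](O)C3)c2c(O)cc(O)c([C@H]3c4c(O)cc(O)cc4O[C@H](c4ccc(O)c(O)c4)[C@@H]3OC(=O)c3cc(O)c(O)c(O)c3)c2O[C@@H]1c1ccc(O)c(O)c1)c1cc(O)c(O)c(O)c1 | target

**Step count and risks**

Total step count: 17. Longest linear sequence: 11 steps (1, 2, 3, 6, 7, 11, 12, 13, 14, 16, 17).

Steps most likely to fail:

Step 11 (carries the label). What may go wrong: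
- The chiral acid may fail to overrule, or may oppose, the facial bias of M, giving poor facial selectivity at C4 of U.
- Exo approach, or a methide with the flavanyl group anti to the quinone oxygen, would give the 3,4-cis series.
- The β-silyl cation may lose silicon instead of closing (styryl transfer).
- The methide may arylate a second molecule.

Fallback with known chemistry: from 2, DDQ and 2-ethoxyethanol in CH2Cl2 would give 4β-(2-ethoxyethoxy)-5,7,3′,4′-tetra-O-benzylepicatechin F1. Me3SiOTf with excess 2 at −20 °C would then join C4 of F1 to C8 of 2, anti to the C2 aryl group, and give 19 directly. The route is rejoined at 19.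

Step 12. What may go wrong:
- Fluoride at silicon may expel the O1 phenoxide (Peterson-type opening of ring C) or the C3 carbanion (protodesilylation).
- The shift at the hindered axial C3 may be slow.

Fallback: a silicon group that already bears oxygen and is oxidised without prior Si–C cleavage by naked fluoride. From 12, lithiation to 13 and chloropentamethyldisiloxane would give 1-{[3,4-bis(benzyloxy)phenyl]ethynyl}-1,1,3,3,3-pentamethyldisiloxane F2. Lindlar reduction would give the (Z)-alkenyl disiloxane F3. The conditions of step 11 with 10 would give the C3-(pentamethyldisiloxanyl) cycloadduct F4. KF, KHCO3 and H2O2 in THF/MeOH would give octa-O-benzyl procyanidin B2 3-O-TBS ether on M F5, and Bu4NF would then free the last hydroxyl. The route is rejoined at 19.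

Step 16. What may go wrong:
- The electrophile may condense with itself through the free C8 of ring A of U.
- Attack may occur at C6 of 24 instead of C8.
- The acid may scramble the existing interflavan bond.

Fallback by bromine capping: from 22, NBS in CH2Cl2 at −78 °C should brominate the most nucleophilic free position and give the 8-bromo (ring A of U) galloylated dimer F6. Me3SiOTf with 24 would give the 8-bromo octadeca-O-benzyl trimer F7, which can no longer act as a C8 nucleophile. H2 over Pd(OH)2/C with Et3N would remove bromine together with the benzyl groups. The route is rejoined at 26.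

Further compounds
F1 | step 11 | 4β-(2-ethoxyethoxy)-5,7,3′,4′-tetra-O-benzylepicatechin | O[C@@H]1[C@@H](OCCOCC)c2c(OCc9ccccc9)cc(OCc9ccccc9)cc2O[C@@H]1c1ccc(OCc9ccccc9)c(OCc9ccccc9)c1
F2 | step 12 | 1-{[3,4-bis(benzyloxy)phenyl]ethynyl}-1,1,3,3,3-pentamethyldisiloxane | C[Si](C)(C)O[Si](C)(C)C#Cc1ccc(OCc9ccccc9)c(OCc9ccccc9)c1
F3 | step 12 | (Z)-1-{2-[3,4-bis(benzyloxy)phenyl]ethenyl}-1,1,3,3,3-pentamethyldisiloxane | C[Si](C)(C)O[Si](C)(C)/C=C\c1ccc(OCc9ccccc9)c(OCc9ccccc9)c1
F4 | step 12 | protected U–M dimer with pentamethyldisiloxanyl at C3 of U (2,3-cis-3,4-trans), 3-O-TBS on M | CC(C)(C)[Si](C)(C)O[C@@H]1Cc2c(OCc9ccccc9)cc(OCc9ccccc9)c([C@H]3c4c(OCc9ccccc9)cc(OCc9ccccc9)cc4O[C@H](c4ccc(OCc9ccccc9)c(OCc9ccccc9)c4)[C@@H]3[Si](C)(C)O[Si](C)(C)C)c2O[C@@H]1c1ccc(OCc9ccccc9)c(OCc9ccccc9)c1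
F5 | step 12 | octa-O-benzyl procyanidin B2 3-O-TBS ether on M (3-hydroxyl of U free) | CC(C)(C)[Si](C)(C)O[C@@H]1Cc2c(OCc9ccccc9)cc(OCc9ccccc9)c([C@H]3c4c(OCc9ccccc9)cc(OCc9ccccc9)cc4O[C@H](c4ccc(OCc9ccccc9)c(OCc9ccccc9)c4)[C@@H]3O)c2O[C@@H]1c1ccc(OCc9ccccc9)c(OCc9ccccc9)c1
F6 | step 16 | compound 22 brominated at C8 of ring A of U | O=C(O[C@@H]1[C@@H](OCCOCC)c2c(OCc9ccccc9)cc(OCc9ccccc9)c([C@H]3c4c(OCc9ccccc9)cc(OCc9ccccc9)c(Br)c4O[C@H](c4ccc(OCc9ccccc9)c(OCc9ccccc9)c4)[C@@H]3OC(=O)c3cc(OCc9ccccc9)c(OCc9ccccc9)c(OCc9ccccc9)c3)c2O[C@@H]1c1ccc(OCc9ccccc9)c(OCc9ccccc9)c1)c1cc(OCc9ccccc9)c(OCc9ccccc9)c(OCc9ccccc9)c1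
F7 | step 16 | compound 25 brominated at C8 of ring A of U | O=C(O[C@@H]1[C@@H](c2c(OCc9ccccc9)cc(OCc9ccccc9)c3c2O[C@H](c2ccc(OCc9ccccc9)c(OCc9ccccc9)c2)[C@@H](O)C3)c2c(OCc9ccccc9)cc(OCc9ccccc9)c([C@H]3c4c(OCc9ccccc9)cc(OCc9ccccc9)c(Br)c4O[C@H](c4ccc(OCc9ccccc9)c(OCc9ccccc9)c4)[C@@H]3OC(=O)c3cc(OCc9ccccc9)c(OCc9ccccc9)c(OCc9ccccc9)c3)c2O[C@@H]1c1ccc(OCc9ccccc9)c(OCc9ccccc9)c1)c1cc(OCc9ccccc9)c(OCc9ccccc9)c(OCc9ccccc9)c1
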